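The target is the meso isomer: a mirror plane bisects the C2–C3 bond of the butane chain, so the benzylic carbons C1 and C4 are equivalent and each carries the same 4-hydroxy-3,5-dimethoxyphenyl ring. Both C1–aryl and C4–aryl bonds are therefore cut at once, giving a meso 2,3-dimethylbutane-1,4-diyl bis-electrophile and two equivalents of an O-benzyl-protected arylmagnesium bromide. One copper-catalysed operation joins both rings without touching C2 or C3, which lie one carbon away. The bis-tosylate precursor comes from 2,3-dimethylmaleic anhydride, whose ring-locked Z alkene is hydrogenated syn to fix the meso relationship before reductive ring opening.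

Key step: step 5

Assumption: the arylmagnesium bromide is prepared as a THF solution and consumed directly, so its formation is counted inside step 5; the chain is numbered C1–C4 with the stereocentres at C2 and C3.

Step 1
Reactants: 1 2,3-dimethylmaleic anhydride
Product: 2 cis-2,3-dimethylsuccinic anhydride (meso, (3R,4S)-3,4-dimethyloxolane-2,5-dione)
Conditions: H2 (4 atm), PtO2 (5 mol%), dry EtOAc, rt
Reagents that add atoms: none
Why: Heterogeneous catalytic hydrogenation adds both hydrogens to one face of the ring-held Z tetrasubstituted alkene, so the two new stereocentres are created together with the methyls cis (meso), and neutral anhydrous conditions with a platinum catalyst limit alkene migration and enolisation that would leak to the trans isomer.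

Step 2
Reactants: 2 cis-2,3-dimethylsuccinic anhydride
Product: 3 meso-(2R,3S)-2,3-dimethylbutane-1,4-diol
Conditions: LiAlH4 (2 equiv), THF, 0 °C → reflux (2 added slowly to the hydride); Na2SO4·10H2O quench, filtration
Reagents that add atoms: none
Why: Exhaustive hydride reduction of a cyclic anhydride to the 1,4-diol, in which slow addition of 2 to excess hydride should reduce every carbonyl faster than the alpha-hydrogens can epimerise, after which C2 and C3 bear no acidic hydrogen; the solid-hydrate quench avoids aqueous extraction of the water-soluble diol.

Step 3
Reactants: 3 meso-2,3-dimethylbutane-1,4-diol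
Product: 4 meso-(2R,3S)-2,3-dimethylbutane-1,4-diyl bis(4-methylbenzenesulfonate)
Conditions: TsCl (2.6 equiv), pyridine, −10 → 0 °C; cold dilute HCl work-up
Reagents that add atoms: 4-methylbenzenesulfonyl chloride (TsCl), Cc1ccc(cc1)S(=O)(=O)Cl
Why: O-sulfonylation of both primary alcohols, with excess TsCl and low temperature so that the second sulfonylation outruns closure of the mono-tosylate to a tetrahydrofuran; only O–H bonds react, so the stereocentres are untouched.

Step 4
Reactants: 5 4-bromo-2,6-dimethoxyphenol; 6 benzyl bromide
Product: 7 2-(benzyloxy)-5-bromo-1,3-dimethoxybenzene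
Conditions: K2CO3, DMF, 60 °C
Reagents that add atoms: none
Why: Williamson ether synthesis, in which the phenoxide, although flanked by two methoxy groups, should alkylate cleanly with the reactive benzylic bromide while the aryl bromide stays inert.

Step 5
Reactants: 4 meso-2,3-dimethylbutane-1,4-diyl bis(4-methylbenzenesulfonate); 7 2-(benzyloxy)-5-bromo-1,3-dimethoxybenzene
Product: 9 meso-(2R,3S)-1,4-bis[4-(benzyloxy)-3,5-dimethoxyphenyl]-2,3-dimethylbutane, via arylmagnesium bromide 8 (not isolated)
Conditions: 7 (3 equiv), Mg turnings (I2-activated), THF, 40 °C; then added to 4 (1 equiv), Li2CuCl4 (10 mol%), 1-phenylpropyne (20 mol%), THF, −20 °C → rt; aq. NH4Cl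
Reagents that add atoms: none
Why: Magnesium inserts into the C–Br bond of 7 to give 8, which transmetalates to the copper catalyst (the divalent copper salt is first reduced by 8 to monovalent copper) to form an arylcuprate; this attacks the primary carbon of each C–OTs group (C1 and C4 of the chain) in an SN2-type oxidative addition, and the resulting trivalent alkyl(aryl)copper species reductively eliminates the aryl–CH2 bond and returns the catalyst. The closest known reaction type is the Kochi-type copper-catalysed coupling of Grignard reagents with primary alkyl tosylates, here run at both ends of one 1,4-bis-tosylate. No ring is closed and no stereocentre is created: C2 and C3 sit one carbon away from the reacting centres, carry neither a leaving group nor an acidic hydrogen, and so keep the meso relationship fixed in step 1. The step needs only chemoselectivity, substitution over elimination, reduction and biaryl formation, and this is secured by two equivalent primary (merely beta-branched) sulfonates, excess 8, exclusion of oxygen and the alkyne additive that stabilises the organocopper intermediates. The mono-arylated tosylate formed first is the same kind of electrophile as 4 and has no intramolecular escape route, so it is simply carried on to 9. LiCl is left out of the Grignard preparation so that tosylate is not diverted to a slow-reacting alkyl chloride, whereas any exchange to alkyl bromide by MgBr2 is harmless.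

Step 6
Reactants: 9 meso-1,4-bis[4-(benzyloxy)-3,5-dimethoxyphenyl]-2,3-dimethylbutane
Product: 10 meso-(2R,3S)-1,4-bis(4-hydroxy-3,5-dimethoxyphenyl)-2,3-dimethylbutane (target)
Conditions: H2 (1 atm), 10% Pd/C, EtOAc–MeOH, rt
Reagents that add atoms: none
Why: Catalytic hydrogenolysis should cleave both benzylic C–O bonds of the aryl benzyl ethers, while the aryl methyl ethers, the C–C bonds of the chain and the remote sp3 stereocentres are inert under these neutral conditions.

Compound list
1 | 2,3-dimethylmaleic anhydride (3,4-dimethylfuran-2,5-dione) | CC1=C(C)C(=O)OC1=O | starting material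
2 | cis-2,3-dimethylsuccinic anhydride (meso, (3R,4S)-3,4-dimethyloxolane-2,5-dione) | C[C@@H]1[C@H](C)C(=O)OC1=O | intermediate
3 | meso-(2R,3S)-2,3-dimethylbutane-1,4-diol | OC[C@@H](C)[C@@H](C)CO | intermediate
4 | meso-(2R,3S)-2,3-dimethylbutane-1,4-diyl bis(4-methylbenzenesulfonate) | Cc1ccc(cc1)S(=O)(=O)OC[C@@H](C)[C@@H](C)COS(=O)(=O)c1ccc(C)cc1 | intermediate
5 | 4-bromo-2,6-dimethoxyphenol | COc1cc(Br)cc(OC)c1O | starting material
6 | benzyl bromide | BrCc1ccccc1 | starting material
7 | 2-(benzyloxy)-5-bromo-1,3-dimethoxybenzene | COc1cc(Br)cc(OC)c1OCc1ccccc1 | intermediate
8 | [4-(benzyloxy)-3,5-dimethoxyphenyl]magnesium bromide | COc1cc([Mg]Br)cc(OC)c1OCc1ccccc1 | intermediate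
9 | meso-(2R,3S)-1,4-bis[4-(benzyloxy)-3,5-dimethoxyphenyl]-2,3-dimethylbutane | COc1cc(C[C@@H](C)[C@@H](C)Cc2cc(OC)c(OCc3ccccc3)c(OC)c2)cc(OC)c1OCc1ccccc1 | intermediate
10 | meso-(2R,3S)-1,4-bis(4-hydroxy-3,5-dimethoxyphenyl)-2,3-dimethylbutane | COc1cc(C[C@@H](C)[C@@H](C)Cc2cc(OC)c(O)c(OC)c2)cc(OC)c1O | target

Total step count: 6
Longest linear sequence: 5 steps (1 → 2 → 3 → 4 → 9 → 10, steps 1, 2, 3, 5 and 6); the aryl branch (5 → 7 → 9) joins at step 5.

Steps most likely to fail

Step 5. The risks are slow magnesium insertion into the electron-rich aryl bromide, and a second substitution at the beta-branched primary sulfonate that stalls while the Grignard reagent is consumed by biaryl formation or attack at sulfur. The fallback reverses the polarity of the same two bonds and sets out from 4. Sodium iodide in refluxing acetone should exchange both sulfonates to give meso-1,4-diiodo-2,3-dimethylbutane F1. Activated zinc dust with LiCl in THF at 40 °C should insert into both C–I bonds to give the bis(iodozinc) reagent meso-(2,3-dimethylbutane-1,4-diyl)bis(iodozinc) F2. A Negishi coupling of F2 with bromide 7 (2.2 equiv), catalysed by Pd(OAc)2 and SPhos in THF at 50 °C, should then form both aryl–CH2 bonds. The route is rejoined at 9.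

Step 1. The risks are slow hydrogen uptake by the tetrasubstituted alkene, and alkene migration on the metal surface before reduction, which would erode the cis selectivity. The fallback sets out from 1 and reduces the carbonyls before the alkene. Excess i-Bu2AlH in toluene (−78 °C → rt) should give (Z)-2,3-dimethylbut-2-ene-1,4-diol F3. Hydroxyl-directed homogeneous hydrogenation with [Ir(cod)(PCy3)(py)]PF6 under H2 in CH2Cl2 at rt should then add hydrogen syn across the Z alkene and give the meso diol directly. The route is rejoined at 3.

Step 3. The risk is intramolecular displacement within the mono-sulfonate, closing a tetrahydrofuran ring before the second hydroxyl is sulfonylated. The fallback sets out from 3 and changes the electrophile class used in the coupling. MsCl and Et3N in CH2Cl2 at −30 °C (fast sulfene-type mesylation) should give meso-2,3-dimethylbutane-1,4-diyl dimethanesulfonate F4. LiBr in refluxing acetone should convert it into meso-1,4-dibromo-2,3-dimethylbutane F5. The dibromide is then coupled with arylmagnesium bromide 8 under the Li2CuCl4 conditions of step 5. The route is rejoined at 9.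

Further compounds
F1 | step 5 | meso-1,4-diiodo-2,3-dimethylbutane | IC[C@@H](C)[C@@H](C)CI
F2 | step 5 | meso-(2,3-dimethylbutane-1,4-diyl)bis(iodozinc) | I[Zn]C[C@@H](C)[C@@H](C)C[Zn]I
F3 | step 1 | (Z)-2,3-dimethylbut-2-ene-1,4-diol | OC/C(C)=C(C)\CO
F4 | step 3 | meso-2,3-dimethylbutane-1,4-diyl dimethanesulfonate | CS(=O)(=O)OC[C@@H](C)[C@@H](C)COS(C)(=O)=O
F5 | step 3 | meso-1,4-dibromo-2,3-dimethylbutane | BrC[C@@H](C)[C@@H](C)CBr
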